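A small charge of initiator stands in this flask: 7.3 mM against 1.5 M of free monomer, 0.487% by amount. We want the most monomer in chains it reaches.

| setting | dusk | dawn | winter | flask |
|---|---|---|---|---|
| free monomer | 1 M | 2.2 M | 1.5 M | 1.5 M |
| initiator | 7.3 mM | 7.3 mM | 15 mM | 7.3 mM |
| remark | run made earlier | run made earlier | run made earlier |  |
| time |  |  |  | 6.0 d |

| run | time / d | monomer in chains / % | free monomer / % |
|---|---|---|---|
| dusk | 0.625 | 7.5 | 90.0 |
| dusk | 0.833 | 9.9 | 86.9 |
| dusk | 1.25 | 13.9 | 82.6 |
| dusk | 1.67 | 15.6 | 79.4 |
| dusk | 2.50 | 14.4 | 71.7 |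
| dusk | 3.00 | 16.3 | 68.9 |
| dusk | 5.00 | 13.6 | 62.7 |
| dawn | 0.625 | 6.6 | 91.1 |
| dawn | 0.833 | 9.1 | 86.7 |
| dawn | 1.25 | 10.2 | 81.5 |
| dawn | 1.67 | 10.4 | 77.8 |
| dawn | 2.50 | 10.5 | 69.4 |
| dawn | 3.00 | 10.8 | 66.6 |
| dawn | 5.00 | 6.9 | 57.7 |
| winter | 0.625 | 11.3 | 85.1 |
| winter | 1.04 | 15.0 | 79.0 |
| winter | 1.67 | 18.2 | 69.0 |
| winter | 3.00 | 19.7 | 57.4 |
| winter | 5.00 | 15.7 | 45.3 |

(readings scatter by 1 percentage point)

* the moment within 6.0 d at which there is most monomer in chains
* the amount of monomer in chains, in percent of the free monomer charged, at that time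



Yet the dusk run, with that same initiator charge, read 15.6% in chains at 1.67 d, which at 1 M of free monomer is 21.4 times the initiator charged. The two numbers fit if one initiator opens a chain that takes up many monomers. So we suppose, for the initiator's balance, that chains open in proportion to the initiator and close in pairs. A steady feed into a second-order drain levels at the root of the feed, so we try a root for the peak.

We take the highest chain reading as a fraction and divide it by the root of initiator over free monomer charged; putting the free monomer under the root is a trial on the runs, not something the supposition gives. Dusk, dawn and winter give 1.91, 1.87 and 1.97, with mean 1.92, our peak number h. For the flask, h times its root gives 13.4%.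

The forecast says 12.7% at 2.4 d, on the ground that “it has the same initiator as dusk and dawn”; our figure stands above it.

The flask gives 13.7% at 2.47 d, and the forecast stands within its margins.

    free monomer + initiating radical → growing radical + monomer in chains (k = 1.90 × 10⁵ M⁻¹ min⁻¹)
    2 growing radical → dead chain (k = 3.10 × 10⁷ M⁻¹ s⁻¹)
    initiator → 2 initiating radical (k = 6.70 × 10⁻⁴ min⁻¹)
    free monomer + monomer in chains → side product (k = 1.70 × 10⁻⁴ M⁻¹ min⁻¹)
    free monomer + growing radical → monomer in chains + growing radical, rate k5*[growing radical]*[free monomer] (k = 2200 M⁻¹ min⁻¹)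

The flask's peak over its root is 1.96, beside the h of 1.92 read from the runs. The largest single effect on the flask's peak is the pairing of growing radicals into dead chain: the run without that step reaches 99.9% instead of 13.7%. For the neighbour flask with 0.0029 M of initiator, h gives 8.44%; the computed peak there is 8.74%.

(The earlier runs and the new flask come from a simulation for an exercise, noise included.)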